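**Retrosynthetic overview**
1. Target 21 ⇐ hydrogenolysis of tribenzyl ether 20 ⇐ Suzuki–Miyaura union (C3–C1′) of iodochromone 7 (rings A and C) with the ring B chromanyl boronate 19.
2. Key disconnection: both C–O bonds of the dihydropyran (O1–C2 and C3–OH) come from o-prenylphenol 14 by phenol-directed asymmetric epoxidation (sets C3 as R) and 6-endo attack of the phenol oxygen.
3. 14 ⇐ aromatic Claisen rearrangement of 1,1-dimethylallyl ether 13 ⇐ O-allylation of iodophenol 9 ⇐ ortho-iodination of 3-(benzyloxy)phenol 8. The iodine blocks one ortho site and is the coupling handle.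
4. 7 ⇐ iodocyclisation of the enaminone of dibenzyl phloroacetophenone 3 (pyranone C–O closure).
5. Ring order: pyranone ring C (step 2), dihydropyran ring (step 7), then the biaryl bond (step 8).

In step 7 the enantiomer of ligand L [trans-N,N′-dihydroxy-N,N′-bis(diphenylacetyl)cyclohexane-1,2-diamine] is chosen to give the (R)-epoxide; the sense is checked once against 17 made by the fallback.

**Route**

Step 1
Reactants: 1 1-(2,4,6-trihydroxyphenyl)ethan-1-one; 2 benzyl bromide
Product: 3 1-[2,4-bis(benzyloxy)-6-hydroxyphenyl]ethan-1-one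
Conditions: BnBr (2.1 equiv), K2CO3, DMF, 50 °C
Reagents that add atoms: benzyl bromide 2, BrCc1ccccc1
Why: Williamson etherification takes the two hydroxyls that are not hydrogen-bonded to the ketone, so two equivalents of BnBr leave the chelated ortho-hydroxyl needed for ring closure.

Step 2
Reactants: 3 1-[2,4-bis(benzyloxy)-6-hydroxyphenyl]ethan-1-one; 4 N,N-dimethylformamide dimethyl acetal; 5 iodine
Product: 7 5,7-bis(benzyloxy)-3-iodo-4H-chromen-4-one, via enaminone 6 (not isolated)
Conditions: DMF-DMA, 95 °C; then I2, CHCl3, rt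
Reagents that add atoms: N,N-dimethylformamide dimethyl acetal 4, COC(OC)N(C)C; iodine 5, II
Why: Condensation with the amide acetal gives the enaminone, and the known iodine-induced cyclisation then closes the pyranone O1–C2 bond with loss of dimethylamine and leaves iodine at C3.

Step 3
Reactants: 8 3-(benzyloxy)phenol; 5 iodine
Product: 9 5-(benzyloxy)-2-iodophenol
Conditions: I2, NaHCO3, THF–H2O, 0 °C → rt
Reagents that add atoms: iodine 5, II
Why: Electrophilic aromatic iodination of the phenoxide goes ortho to the free hydroxyl and para to the ether oxygen (the site between the two oxygens is hindered), as for other 3-alkoxyphenols, which fixes which oxygen becomes the pyran oxygen.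

Step 4
Reactants: 10 2-methylbut-3-en-2-ol; 11 di-tert-butyl dicarbonate
Product: 12 tert-butyl 2-methylbut-3-en-2-yl carbonate
Conditions: n-BuLi, THF, −78 °C; then Boc2O, → rt; H2O quench
Reagents that add atoms: di-tert-butyl dicarbonate 11, CC(C)(C)OC(=O)OC(=O)OC(C)(C)C
Why: Acylation of the lithium tert-alkoxide with Boc2O gives the mixed carbonate, the standard activation of a tertiary allylic alcohol for allylic substitution.

Step 5
Reactants: 9 5-(benzyloxy)-2-iodophenol; 12 tert-butyl 2-methylbut-3-en-2-yl carbonate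
Product: 13 4-(benzyloxy)-1-iodo-2-[(2-methylbut-3-en-2-yl)oxy]benzene
Conditions: Pd(PPh3)4 (2 mol%), 4 Å MS, THF, 0 °C
Reagents that add atoms: tert-butyl 2-methylbut-3-en-2-yl carbonate 12, C=CC(C)(C)OC(=O)OC(C)(C)C
Why: Tsuji–Trost decarboxylative O-allylation, in which zerovalent palladium ionises the carbonate faster than it inserts into the hindered electron-rich C–I bond and the phenoxide attacks the more substituted allyl terminus under kinetic control at 0 °C to give the tertiary ether.

Step 6
Reactants: 13 4-(benzyloxy)-1-iodo-2-[(2-methylbut-3-en-2-yl)oxy]benzene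
Product: 14 3-(benzyloxy)-6-iodo-2-(3-methylbut-2-en-1-yl)phenol
Conditions: PhNEt2, 125 °C
Reagents that add atoms: none
Why: Aromatic Claisen rearrangement, whose [3,3] shift can end only at the ortho carbon not blocked by iodine, turns the 1,1-dimethylallyl unit into a prenyl group and rearomatises to the phenol.

Step 7
Reactants: 14 3-(benzyloxy)-6-iodo-2-(3-methylbut-2-en-1-yl)phenol; 15 cumene hydroperoxide
Product: 17 (3R)-5-(benzyloxy)-8-iodo-2,2-dimethyl-3,4-dihydro-2H-chromen-3-ol, via epoxide 16 (not isolated)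
Conditions: Hf(OtBu)4 (10 mol%), ligand L (12 mol%, enantiomer as required for 16), DMPU (20 mol%), 4 Å MS, cumene hydroperoxide (1.1 equiv), PhMe, 0 °C; then CSA (10 mol%), 0 °C
Reagents that add atoms: cumene hydroperoxide 15, CC(C)(OO)c1ccccc1
Why: Proposed new method: phenol-directed asymmetric epoxidation on a tetravalent hafnium bishydroxamate followed in the same flask by acid-triggered 6-endo ring closure; the phenol of 14 is a bishomoallylic hydroxyl (O–C(ar)–C(ar)–CH2–CH=C) that binds hafnium as the aryloxide beside the η2-cumylperoxide, so oxygen is delivered inside the C2-symmetric ligand pocket to one face of the trisubstituted alkene and only metal-bound alkene reacts (no background epoxidation), the d0 metal cannot oxidise the electron-rich phenol as pentavalent vanadium would, and CSA then lets the same phenol oxygen open the epoxide at its tertiary carbon so the secondary C–O bond made in the epoxidation is untouched and becomes the (R)-C3–OH; the closest known reaction types are the Zr/Hf–bishydroxamic acid asymmetric epoxidation of homoallylic and bishomoallylic aliphatic alcohols and the acid-mediated 6-endo cyclisation of o-(epoxyprenyl)phenols to 3-hydroxy-2,2-dimethylchromans.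

Step 8
Reactants: 17 (3R)-5-(benzyloxy)-8-iodo-2,2-dimethyl-3,4-dihydro-2H-chromen-3-ol; 18 bis(pinacolato)diboron; 7 5,7-bis(benzyloxy)-3-iodo-4H-chromen-4-one
Product: 20 5,7-bis(benzyloxy)-3-[(3R)-5-(benzyloxy)-3-hydroxy-2,2-dimethyl-3,4-dihydro-2H-chromen-8-yl]-4H-chromen-4-one, via boronate 19 (not isolated)
Conditions: B2pin2 (1.1 equiv), PdCl2(dppf) (5 mol%), KOAc, 1,4-dioxane, 85 °C; then 7, aq. K3PO4, 85 °C
Reagents that add atoms: bis(pinacolato)diboron 18, CC1(C)OB(OC1(C)C)B1OC(C)(C)C(C)(C)O1 (its boron is carried only in 19); 5,7-bis(benzyloxy)-3-iodo-4H-chromen-4-one 7, O=c1c(I)coc2cc(OCc3ccccc3)cc(OCc3ccccc3)c12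
Why: Miyaura borylation of the aryl iodide and Suzuki–Miyaura coupling with the 3-iodochromone in one flask form the C3–C1′ bond without touching the free alcohol, the benzyl ethers or the stereocenter.

Step 9
Reactants: 20 5,7-bis(benzyloxy)-3-[(3R)-5-(benzyloxy)-3-hydroxy-2,2-dimethyl-3,4-dihydro-2H-chromen-8-yl]-4H-chromen-4-one
Product: 21 5,7-dihydroxy-3-[(3R)-3,5-dihydroxy-2,2-dimethyl-3,4-dihydro-2H-chromen-8-yl]-4H-chromen-4-one
Conditions: H2 (1 atm), Pd/C, EtOAc–MeOH, rt
Reagents that add atoms: none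
Why: Hydrogenolysis of the three aryl benzyl ethers on Pd/C at 1 atm is much faster than reduction of the chromone C2=C3 bond, so the reaction is stopped at full debenzylation and the carbinol stereocenter is unaffected.

**Compound list**
1 | 1-(2,4,6-trihydroxyphenyl)ethan-1-one | CC(=O)c1c(O)cc(O)cc1O | starting material
2 | benzyl bromide | BrCc1ccccc1 | starting material
3 | 1-[2,4-bis(benzyloxy)-6-hydroxyphenyl]ethan-1-one | CC(=O)c1c(O)cc(OCc2ccccc2)cc1OCc1ccccc1 | intermediate
4 | N,N-dimethylformamide dimethyl acetal | COC(OC)N(C)C | starting material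
5 | iodine | II | starting material
6 | (E)-1-[2,4-bis(benzyloxy)-6-hydroxyphenyl]-3-(dimethylamino)prop-2-en-1-one | CN(C)/C=C/C(=O)c1c(O)cc(OCc2ccccc2)cc1OCc1ccccc1 | intermediate
7 | 5,7-bis(benzyloxy)-3-iodo-4H-chromen-4-one | O=c1c(I)coc2cc(OCc3ccccc3)cc(OCc3ccccc3)c12 | intermediate
8 | 3-(benzyloxy)phenol | Oc1cccc(OCc2ccccc2)c1 | starting material
9 | 5-(benzyloxy)-2-iodophenol | Oc1cc(OCc2ccccc2)ccc1I | intermediate
10 | 2-methylbut-3-en-2-ol | C=CC(C)(C)O | starting material
11 | di-tert-butyl dicarbonate | CC(C)(C)OC(=O)OC(=O)OC(C)(C)C | starting material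
12 | tert-butyl 2-methylbut-3-en-2-yl carbonate | C=CC(C)(C)OC(=O)OC(C)(C)C | intermediate
13 | 4-(benzyloxy)-1-iodo-2-[(2-methylbut-3-en-2-yl)oxy]benzene | C=CC(C)(C)Oc1cc(OCc2ccccc2)ccc1I | intermediate
14 | 3-(benzyloxy)-6-iodo-2-(3-methylbut-2-en-1-yl)phenol | CC(C)=CCc1c(O)c(I)ccc1OCc1ccccc1 | intermediate
15 | cumene hydroperoxide | CC(C)(OO)c1ccccc1 | starting material
16 | 3-(benzyloxy)-2-{[(2R)-3,3-dimethyloxiran-2-yl]methyl}-6-iodophenol | CC1(C)O[C@@H]1Cc1c(O)c(I)ccc1OCc1ccccc1 | intermediate
17 | (3R)-5-(benzyloxy)-8-iodo-2,2-dimethyl-3,4-dihydro-2H-chromen-3-ol | CC1(C)Oc2c(I)ccc(OCc3ccccc3)c2C[C@H]1O | intermediate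
18 | bis(pinacolato)diboron | CC1(C)OB(OC1(C)C)B1OC(C)(C)C(C)(C)O1 | starting material
19 | (3R)-5-(benzyloxy)-2,2-dimethyl-8-(4,4,5,5-tetramethyl-1,3,2-dioxaborolan-2-yl)-3,4-dihydro-2H-chromen-3-ol | CC1(C)Oc2c(B3OC(C)(C)C(C)(C)O3)ccc(OCc3ccccc3)c2C[C@H]1O | intermediate
20 | 5,7-bis(benzyloxy)-3-[(3R)-5-(benzyloxy)-3-hydroxy-2,2-dimethyl-3,4-dihydro-2H-chromen-8-yl]-4H-chromen-4-one | CC1(C)Oc2c(-c3coc4cc(OCc5ccccc5)cc(OCc5ccccc5)c4c3=O)ccc(OCc3ccccc3)c2C[C@H]1O | intermediate
21 | 5,7-dihydroxy-3-[(3R)-3,5-dihydroxy-2,2-dimethyl-3,4-dihydro-2H-chromen-8-yl]-4H-chromen-4-one | CC1(C)Oc2c(-c3coc4cc(O)cc(O)c4c3=O)ccc(O)c2C[C@H]1O | target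

**Step count and risks**
Total steps: 9. Longest linear sequence: 6 (steps 3, 5, 6, 7, 8, 9, from 8 to 21).

The three steps most likely to fail:

Step 7 (the proposed new step). It may give low enantioselectivity, slow turnover through aryloxide binding, or the 5-exo dihydrobenzofuran. The fallback uses only known chemistry, sets out from 9 and comes back at 17, replacing steps 5 to 7. Compound 9 is heated with 1,1-diethoxy-3-methylbut-2-ene and 3-picoline in xylene at 140 °C (condensation, then oxa-6π electrocyclisation) to give 5-(benzyloxy)-8-iodo-2,2-dimethyl-2H-chromene F1. Jacobsen–Katsuki epoxidation with (R,R)-(salen)MnCl [the chloromanganese complex of N,N′-bis(3,5-di-tert-butylsalicylidene)-(1R,2R)-cyclohexane-1,2-diamine], NaOCl and 4-phenylpyridine N-oxide in CH2Cl2 at 0 °C gives (3R,4R)-5-(benzyloxy)-3,4-epoxy-8-iodo-2,2-dimethyl-3,4-dihydro-2H-chromene F2. LiAlH4 in THF at −20 to 0 °C delivers hydride to benzylic C4 only, which leaves the C3–O bond and its configuration intact and gives 17.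

Step 8 (one-flask borylation and Suzuki–Miyaura coupling). The electron-rich ortho-alkoxy boronate may protodeboronate, and the iodochromone is sensitive to aqueous base. The fallback is a base-free Negishi coupling that sets out from 17 and comes back at 20. iPrMgCl·LiCl (2.2 equiv, THF, −20 °C → rt) deprotonates the alcohol and exchanges iodine for magnesium to give chloromagnesium (3R)-5-(benzyloxy)-8-(chloromagnesio)-2,2-dimethyl-3,4-dihydro-2H-chromen-3-olate F3. ZnCl2 converts it into [(3R)-5-(benzyloxy)-3-(chloromagnesiooxy)-2,2-dimethyl-3,4-dihydro-2H-chromen-8-yl]zinc chloride F4. F4 is coupled with 7 using Pd(PPh3)4 (5 mol%) in THF at 50 °C, and aqueous work-up gives 20.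

Step 5 (palladium-catalysed tertiary O-allylation). It may give the linear prenyl ether, or the catalyst may be lost to insertion into the C–I bond. The fallback avoids the O-allylation and Claisen pair, sets out from 9 and comes back at 14. NaH in toluene converts 9 into sodium 5-(benzyloxy)-2-iodophenolate F5. This tight ion pair is C-alkylated by prenyl bromide in toluene (rt → 40 °C) at its only free ortho carbon, the known ortho-C-prenylation of phenoxides in non-polar media, to give 14 directly.

**Further compounds**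
F1 | step 7 | 5-(benzyloxy)-8-iodo-2,2-dimethyl-2H-chromene | CC1(C)C=Cc2c(OCc3ccccc3)ccc(I)c2O1
F2 | step 7 | (3R,4R)-5-(benzyloxy)-3,4-epoxy-8-iodo-2,2-dimethyl-3,4-dihydro-2H-chromene | CC1(C)Oc2c(I)ccc(OCc3ccccc3)c2[C@H]2O[C@@H]12
F3 | step 8 | chloromagnesium (3R)-5-(benzyloxy)-8-(chloromagnesio)-2,2-dimethyl-3,4-dihydro-2H-chromen-3-olate | CC1(C)Oc2c([Mg]Cl)ccc(OCc3ccccc3)c2C[C@H]1O[Mg]Cl
F4 | step 8 | [(3R)-5-(benzyloxy)-3-(chloromagnesiooxy)-2,2-dimethyl-3,4-dihydro-2H-chromen-8-yl]zinc chloride | CC1(C)Oc2c([Zn]Cl)ccc(OCc3ccccc3)c2C[C@H]1O[Mg]Cl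
F5 | step 5 | sodium 5-(benzyloxy)-2-iodophenolate | [Na+].[O-]c1cc(OCc2ccccc2)ccc1I
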